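A direct plan would take 2,4,6-trihydroxybenzaldehyde A1, C-prenylate it twice with prenyl bromide A2 in aqueous base to the 3,5-diprenyl aldehyde A3, methylate the 4-OH to give A4, and join the formyl carbon of A4 to 3-iodophenol A5 by a palladium-catalysed formyl C–H arylation.
Its weakest steps would be:
- The double C-prenylation of the phloroglucinol nucleus: O-alkylation, mono- and tri-alkylation and geminal (dearomatising) prenylation would all compete, at the very start of the route.
- The mono-O-methylation: it would have to pick one phenol out of three, and the wanted one sits between two prenyl groups.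
- The late palladium acylation: two free chelating phenols, two prenyl alkenes (Heck insertion, oxypalladation to chromans) and a free iodophenol would meet palladium at 100 °C, with decarbonylation as a further exit.

**Retrosynthetic overview**
- Ring A (C1 aroyl, C2/C6 OH, C3/C5 prenyl, C4 OMe) would be formed only in the last step, by isomerising a fully substituted 2-pyranone: lactone opening, then Claisen closure of the C1–C6 bond.
- The pyranone maps atom for atom onto ring A: its 6-CH2 becomes C1, C6 and the ring oxygen become C2 and its OH, C5 and C3 carry the prenyls of C3 and C5, C4–OMe stays C4–OMe, and the lactone C=O becomes C6–OH.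
- Disconnections: C1–C6 (key step); C1–C(=O) by Claisen acylation of the pyranone 6-methyl anion with a 3-silyloxybenzoate; the two prenyl–carbon bonds by Negishi coupling at the 3,5-dibromide of commercial 4-methoxy-6-methyl-2-pyranone.
- Ring order: ring B and the pyranone are bought; ring A closes last.
- By design there is no phenol to C-prenylate (the prenyls go to halogen-marked carbons), no choice among phenols to methylate (the methoxy oxygen is never a free OH; both phenols come from the lactone oxygens), and no palladium step on the free polyphenol (the diaryl ketone comes from enolate acylation).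

Key step: step 5

Remark: the aryl silyl ether is assumed to be methanolysed under the methoxide conditions of the last step (phenolic silyl ethers are cleaved by alkoxide in methanol), so no separate deprotection is planned.

**Route**

Step 1
Reactants: 1 4-methoxy-6-methyl-2H-pyran-2-one; 2 bromine
Product: 4 3,5-dibromo-4-methoxy-6-methyl-2H-pyran-2-one, via 3-bromo-4-methoxy-6-methyl-2H-pyran-2-one 3 (not isolated)
Conditions: Br2 (2.5 equiv), NaOAc (2.5 equiv), AcOH, dark, rt then 50 °C
Reagents that add atoms: bromine (2), BrBr
Why: Electrophilic bromination of the pyranone dienol ether, which should take C3 first (between the lactone carbonyl and the methoxy carbon, giving 3) and then C5 (the β-carbon of the ring enol ether, next to the methoxy carbon), while ionic conditions in the dark with acetate as HBr buffer keep bromine off the 6-methyl group; no stereocentre is formed.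

Step 2
Reactants: 4 3,5-dibromo-4-methoxy-6-methyl-2H-pyran-2-one; 5 prenyl bromide (1-bromo-3-methylbut-2-ene)
Product: 7 4-methoxy-6-methyl-3,5-bis(3-methylbut-2-en-1-yl)-2H-pyran-2-one, via prenylzinc bromide 6 (not isolated)
Conditions: 5 (3.0 equiv), Zn dust (4 equiv), LiCl (3 equiv), THF, 0 °C to rt (gives 6); then 4, Pd(OAc)2 (5 mol %), CPhos (2-dicyclohexylphosphino-2',6'-bis(dimethylamino)biphenyl, 10 mol %), THF, rt to 40 °C
Reagents that add atoms: prenyl bromide (5), CC(C)=CCBr
Why: Negishi cross-coupling in its linear-selective form for allylic zinc halides, in which zerovalent palladium inserts into each C–Br bond, 6 transmetalates, and the bulky biarylphosphine makes reductive elimination from the primary-carbon-bound prenylpalladium faster than its isomerisation to the tertiary allyl isomer, so both prenyl groups should arrive unrearranged at the halogen-marked C3 and C5; no stereocentre is formed.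

Step 3
Reactants: 8 methyl 3-hydroxybenzoate; 9 tert-butyldimethylsilyl chloride
Product: 10 methyl 3-[(tert-butyldimethylsilyl)oxy]benzoate
Conditions: 9 (1.1 equiv), imidazole (2 equiv), DMF, rt
Reagents that add atoms: tert-butyldimethylsilyl chloride (9), CC(C)(C)[Si](C)(C)Cl
Why: Imidazole-promoted O-silylation of the phenol, which removes the acidic ring-B proton so that the ester of 10 stays a good acyl donor toward a carbanion; no stereocentre is formed.

Step 4
Reactants: 7 4-methoxy-6-methyl-3,5-bis(3-methylbut-2-en-1-yl)-2H-pyran-2-one; 10 methyl 3-[(tert-butyldimethylsilyl)oxy]benzoate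
Product: 11 6-(2-{3-[(tert-butyldimethylsilyl)oxy]phenyl}-2-oxoethyl)-4-methoxy-3,5-bis(3-methylbut-2-en-1-yl)-2H-pyran-2-one
Conditions: 7, LiN(SiMe3)2 (2.2 equiv), THF, −78 °C; then 10 (1.1 equiv), −78 to 0 °C; AcOH quench
Reagents that add atoms: methyl 3-[(tert-butyldimethylsilyl)oxy]benzoate (10), COC(=O)c1cccc(O[Si](C)(C)C(C)(C)C)c1
Why: Claisen-type acylation of a vinylogous lactone enolate, in which the only acidic site of 7 (C3 and C5 being blocked by prenyl groups) is the 6-methyl group, whose lithium anion, delocalised to the lactone carbonyl, attacks the non-enolisable aryl ester 10, and the second equivalent of base stores the more acidic product as its enolate; no stereocentre is formed.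

Step 5
Reactants: 11 6-(2-{3-[(tert-butyldimethylsilyl)oxy]phenyl}-2-oxoethyl)-4-methoxy-3,5-bis(3-methylbut-2-en-1-yl)-2H-pyran-2-one
Product: 14 [2,6-dihydroxy-4-methoxy-3,5-bis(3-methylbut-2-en-1-yl)phenyl](3-hydroxyphenyl)methanone (target), via open-chain triketide ester 12 (not isolated), via silylated benzophenone 13 (not isolated)
Conditions: Mg(OMe)2 (8 equiv), MeOH, reflux, 16 h; then cold 1 M HCl to pH 3
Reagents that add atoms: none
Why: Pyranone-to-benzene ring transformation by lactone methanolysis and intramolecular Claisen (Dieckmann-type) condensation: magnesium-bound methoxide adds to the lactone carbonyl of 11 and opens the ring to the open-chain ester 12, held as the magnesium chelate of its 1,3-diketone enolate. The chelated central carbon of that diketone (the former exocyclic CH2, the future C1 of ring A) attacks the methyl ester carbon (the former lactone carbon, the future C6) in a 6-exo-trig closure, methoxide leaves, and enolisation gives the aromatic ring A of 13, in which the former ring oxygen and lactone carbonyl oxygen are the two phenols flanking the ketone and the untouched enol ether is the 4-methoxy group. The closest known reaction type is the magnesium methoxide conversion of 6-(2-oxoalkyl)-4-hydroxy- and 4-methoxy-2-pyranones into acylphloroglucinols, the laboratory counterpart of the polyketide Claisen cyclisation. The step needs C-acylation at C1 to win over return to the 2-pyranone through oxygen, over vinylogous transesterification to a 4-pyranone and over aldol closure onto the aryl ketone; the first two are reversible under methoxide, and the aldol mode would have to use the prenyl-bearing carbon next to the ester and end in a quaternary centre that cannot aromatise, so only the Claisen path should drain into the aromatic magnesium bis-phenoxide chelate. No stereocentre is formed (the racemic C4 centre and the enol ether geometry of 12 disappear on aromatisation), the prenyl groups see only base, and the aryl silyl ether is methanolysed in the same pot to release the ring-B phenol of 14.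

**Compound list**
1 | 4-methoxy-6-methyl-2H-pyran-2-one | CC1=CC(OC)=CC(=O)O1 | starting material
2 | bromine | BrBr | starting material
3 | 3-bromo-4-methoxy-6-methyl-2H-pyran-2-one | CC1=CC(OC)=C(Br)C(=O)O1 | intermediate
4 | 3,5-dibromo-4-methoxy-6-methyl-2H-pyran-2-one | CC1=C(Br)C(OC)=C(Br)C(=O)O1 | intermediate
5 | prenyl bromide (1-bromo-3-methylbut-2-ene) | CC(C)=CCBr | starting material
6 | prenylzinc bromide | CC(C)=CC[Zn]Br | intermediate
7 | 4-methoxy-6-methyl-3,5-bis(3-methylbut-2-en-1-yl)-2H-pyran-2-one | CC1=C(CC=C(C)C)C(OC)=C(CC=C(C)C)C(=O)O1 | intermediate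
8 | methyl 3-hydroxybenzoate | COC(=O)c1cccc(O)c1 | starting material
9 | tert-butyldimethylsilyl chloride | CC(C)(C)[Si](C)(C)Cl | starting material
10 | methyl 3-[(tert-butyldimethylsilyl)oxy]benzoate | COC(=O)c1cccc(O[Si](C)(C)C(C)(C)C)c1 | intermediate
11 | 6-(2-{3-[(tert-butyldimethylsilyl)oxy]phenyl}-2-oxoethyl)-4-methoxy-3,5-bis(3-methylbut-2-en-1-yl)-2H-pyran-2-one | COC1=C(CC=C(C)C)C(=O)OC(CC(=O)c2cccc(O[Si](C)(C)C(C)(C)C)c2)=C1CC=C(C)C | intermediate
12 | methyl (2E)-7-{3-[(tert-butyldimethylsilyl)oxy]phenyl}-3-methoxy-2,4-bis(3-methylbut-2-en-1-yl)-5,7-dioxohept-2-enoate (racemic at C4) | COC(=O)/C(CC=C(C)C)=C(/OC)C(CC=C(C)C)C(=O)CC(=O)c1cccc(O[Si](C)(C)C(C)(C)C)c1 | intermediate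
13 | {3-[(tert-butyldimethylsilyl)oxy]phenyl}[2,6-dihydroxy-4-methoxy-3,5-bis(3-methylbut-2-en-1-yl)phenyl]methanone | COc1c(CC=C(C)C)c(O)c(C(=O)c2cccc(O[Si](C)(C)C(C)(C)C)c2)c(O)c1CC=C(C)C | intermediate
14 | [2,6-dihydroxy-4-methoxy-3,5-bis(3-methylbut-2-en-1-yl)phenyl](3-hydroxyphenyl)methanone (achiral) | COc1c(CC=C(C)C)c(O)c(C(=O)c2cccc(O)c2)c(O)c1CC=C(C)C | target

**Step count**
Total: 5 steps. Longest linear sequence: 4 steps (1, 2, 4, 5); step 3 is a one-step side branch.

**Steps most likely to fail**

1. Step 5. The open-chain magnesium enolate may re-close through oxygen faster than through carbon (back to the 2-pyranone, or to a 4-pyranone with loss of the methoxy group), or methoxide may cleave the aroyl group by retro-Claisen attack on the ketone. The fallback would separate opening from closure. Setting out from 11, brief treatment with NaOMe in MeOH–THF at 0 °C would open the lactone and cleave the silyl ether to give methyl (2E)-7-(3-hydroxyphenyl)-3-methoxy-2,4-bis(3-methylbut-2-en-1-yl)-5,7-dioxohept-2-enoate F1, isolated after buffered work-up. F1 would then be closed irreversibly as its lithium polyanion (LiN(iPr)2, 4.5 equiv, THF, −78 to 0 °C) in a kinetic Dieckmann-type Claisen, coming back to the route at 14.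

2. Step 2. Isomerisation of the prenylpalladium intermediate before reductive elimination would give 1,1-dimethylallyl (reverse-prenyl) groups, and the allylic zinc reagent may add to the lactone carbonyl. The fallback would install an allyl group, which has no such regiochemistry, and build the prenyl terminus afterwards. Setting out from 4, a double Stille coupling with allyltributylstannane F2 (Pd(PPh3)4, DMF, 80 °C) would give 3,5-diallyl-4-methoxy-6-methyl-2H-pyran-2-one F3. Cross-metathesis of F3 with 2-methylbut-2-ene F4 (used as co-solvent, second-generation Grubbs catalyst, CH2Cl2, 40 °C) would then come back to the route at 7.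

3. Step 4. Proton transfer from the acidic product methylene to unreacted lateral anion would stall the conversion, and the lateral anion may add to the lactone of a second pyranone. The fallback would form the bond by aldol addition, whose product is not acidic, and adjust the oxidation level afterwards. Setting out from 7, the lithium anion (LiN(SiMe3)2, 1.1 equiv, THF, −78 °C) would be added to 3-[(tert-butyldimethylsilyl)oxy]benzaldehyde F5 to give the racemic carbinol 6-(2-{3-[(tert-butyldimethylsilyl)oxy]phenyl}-2-hydroxyethyl)-4-methoxy-3,5-bis(3-methylbut-2-en-1-yl)-2H-pyran-2-one F6. Oxidation of the benzylic carbinol of F6 with MnO2 (CH2Cl2, rt) would come back to the route at 11.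

**Further compounds**
F1 | step 5 | methyl (2E)-7-(3-hydroxyphenyl)-3-methoxy-2,4-bis(3-methylbut-2-en-1-yl)-5,7-dioxohept-2-enoate (racemic at C4) | COC(=O)/C(CC=C(C)C)=C(/OC)C(CC=C(C)C)C(=O)CC(=O)c1cccc(O)c1
F2 | step 2 | allyltributylstannane | CCCC[Sn](CCCC)(CCCC)CC=C
F3 | step 2 | 3,5-diallyl-4-methoxy-6-methyl-2H-pyran-2-one | CC1=C(CC=C)C(OC)=C(CC=C)C(=O)O1
F4 | step 2 | 2-methylbut-2-ene | CC=C(C)C
F5 | step 4 | 3-[(tert-butyldimethylsilyl)oxy]benzaldehyde | O=Cc1cccc(O[Si](C)(C)C(C)(C)C)c1
F6 | step 4 | 6-(2-{3-[(tert-butyldimethylsilyl)oxy]phenyl}-2-hydroxyethyl)-4-methoxy-3,5-bis(3-methylbut-2-en-1-yl)-2H-pyran-2-one (racemic) | COC1=C(CC=C(C)C)C(=O)OC(CC(O)c2cccc(O[Si](C)(C)C(C)(C)C)c2)=C1CC=C(C)C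
A1 | direct plan | 2,4,6-trihydroxybenzaldehyde | O=Cc1c(O)cc(O)cc1O
A2 | direct plan | prenyl bromide (1-bromo-3-methylbut-2-ene) | CC(C)=CCBr
A3 | direct plan | 2,4,6-trihydroxy-3,5-bis(3-methylbut-2-en-1-yl)benzaldehyde | O=Cc1c(O)c(CC=C(C)C)c(O)c(CC=C(C)C)c1O
A4 | direct plan | 2,6-dihydroxy-4-methoxy-3,5-bis(3-methylbut-2-en-1-yl)benzaldehyde | COc1c(CC=C(C)C)c(O)c(C=O)c(O)c1CC=C(C)C
A5 | direct plan | 3-iodophenol | Oc1cccc(I)c1
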